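Stephaflavone B is made of flavone unit 1 (5-hydroxy-7,4'-dimethoxyflavone, bonded through C6) and flavone unit 2 (genkwanin, bonded through C3). The three free phenols are masked first: 5-OMe in both units and 4'-OBn in unit 2.
The retrosynthesis then cuts two bonds in one operation, C3(unit 2)–C6(unit 1) and O1–C2 of the pyranone ring of unit 2. This leaves 6-iodo-5,7,4'-trimethoxyflavone and an acyclic 2,4,6-trimethoxyphenyl aryl ynone.
Enabling feature: C3 of unit 2 is the α-carbon of the O1–C2=C3–C4=O array, so it takes up the electrophile when an ortho oxygen of ring A closes onto the ynone. Ring A of unit 2 is 2,4,6-trioxygenated, so its two ortho methoxy groups are equivalent and only one chromone can arise.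
Forward order: unit 1 is finished first by 7-O-methylation, C6 iodination directed by the chelated 5-OH, and 5-O-methylation. The ynone comes from acetylide addition and oxidation, and the key step closes the pyranone ring of unit 2 while joining the units.
BCl3 then frees the three phenols. The 5-OMe groups are told apart from the 7- and 4'-OMe groups by chelation of boron to the peri carbonyl groups.
Stereochemistry: the target has no stereocentre and its biaryl axis is not defined, so nothing has to be controlled.

Key step: step 6

Assumption: the SMILES fixes no configuration at the hindered C3–C6 axis, so no control of axial chirality is attempted.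

Step 1
Reactants: 1 acacetin (5,7-dihydroxy-2-(4-methoxyphenyl)-4H-chromen-4-one)
Product: 2 5-hydroxy-7-methoxy-2-(4-methoxyphenyl)-4H-chromen-4-one
Conditions: MeI (1.05 equiv), K2CO3, acetone, reflux
Reagents that add atoms: iodomethane, CI
Why: Williamson ether synthesis, in which one equivalent of MeI should take only the free and more acidic 7-OH because the 5-OH is tied up in a hydrogen bond to the C4 carbonyl group.

Step 2
Reactants: 2 5-hydroxy-7-methoxy-2-(4-methoxyphenyl)-4H-chromen-4-one
Product: 3 5-hydroxy-6-iodo-7-methoxy-2-(4-methoxyphenyl)-4H-chromen-4-one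
Conditions: BnMe3N[ICl2] (1.1 equiv), CaCO3, CH2Cl2–MeOH, rt
Reagents that add atoms: benzyltrimethylammonium dichloroiodate, C[N+](C)(C)Cc1ccccc1.Cl[I-]Cl
Why: Electrophilic aromatic iodination under buffered, nearly neutral conditions, which in 5-hydroxy-7-alkoxyflavones is known to go ortho to the chelated free 5-OH (C6) and not to C8, so that the linking position of unit 1 is marked here.

Step 3
Reactants: 3 5-hydroxy-6-iodo-7-methoxy-2-(4-methoxyphenyl)-4H-chromen-4-one
Product: 4 6-iodo-5,7-dimethoxy-2-(4-methoxyphenyl)-4H-chromen-4-one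
Conditions: Me2SO4 (excess), K2CO3, acetone, reflux
Reagents that add atoms: dimethyl sulfate, COS(=O)(=O)OC
Why: Williamson ether synthesis under forcing conditions, known for chelated 5-OH groups of flavones; the methyl cap removes the only acidic proton of the fragment, blocks heteroannulation of an ortho-iodophenol with the alkyne in step 6 and, unlike a benzyl cap, offers the arylpalladium no aryl C–H bond for an intramolecular direct arylation.

Step 4
Reactants: 5 1-(benzyloxy)-4-ethynylbenzene; 6 2,4,6-trimethoxybenzaldehyde
Product: 8 racemic 3-[4-(benzyloxy)phenyl]-1-(2,4,6-trimethoxyphenyl)prop-2-yn-1-ol, via lithium acetylide 7 (not isolated)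
Conditions: 5, n-BuLi, THF, −78 °C; then 6, −78 to 0 °C; H2O quench
Reagents that add atoms: none
Why: 1,2-Addition of a lithium acetylide to an aromatic aldehyde, a standard entry to aryl propargylic alcohols; the new carbinol centre is racemic and is erased in step 5.

Step 5
Reactants: 8 racemic 3-[4-(benzyloxy)phenyl]-1-(2,4,6-trimethoxyphenyl)prop-2-yn-1-ol
Product: 9 3-[4-(benzyloxy)phenyl]-1-(2,4,6-trimethoxyphenyl)prop-2-yn-1-one
Conditions: MnO2 (excess), CH2Cl2, rt
Reagents that add atoms: none
Why: MnO2 oxidation of an alcohol that is both benzylic and propargylic, neutral enough for the acid-sensitive substrate and inert towards the alkyne, the benzyl ether and the methyl ethers.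

Step 6
Reactants: 4 6-iodo-5,7-dimethoxy-2-(4-methoxyphenyl)-4H-chromen-4-one; 9 3-[4-(benzyloxy)phenyl]-1-(2,4,6-trimethoxyphenyl)prop-2-yn-1-one
Product: 10 2-[4-(benzyloxy)phenyl]-3-[5,7-dimethoxy-2-(4-methoxyphenyl)-4-oxo-4H-chromen-6-yl]-5,7-dimethoxy-4H-chromen-4-one
Conditions: Pd2(dba)3 (5 mol %), SPhos (20 mol %), AgOAc (2 equiv), 4 Å molecular sieves, 1,4-dioxane, 90 °C
Reagents that add atoms: none
Why: Proposed new method: zerovalent palladium inserts into the C6–I bond of 4, AgOAc takes the iodide, the electrophilic arylpalladium acetate binds the alkyne of 9, one ortho methoxy oxygen attacks the aryl-bearing alkyne carbon anti to the metal, acetate takes the methyl group off the oxonium ion as methyl acetate, and reductive elimination from the aryl(flavon-3-yl)palladium makes the C3–C6 bond between the units. The closest known reaction types are the heteropalladation–reductive elimination of ortho-alkynylphenols, ortho-alkynylanilides and N-tert-butyl ortho-alkynylbenzaldimines with aryl halides (the imines likewise use a neutral nucleophile that sheds its alkyl group) and the ICl-induced closure of ortho-methoxyaryl ynones to 3-iodochromones; new is the use of an arylpalladium species in place of the iodonium source on such a ynone. The pyranone ring of unit 2 closes 6-endo-dig at O1–C2, preferred to 5-exo-dig because the carbonyl group polarises the alkyne so that oxygen goes to the β-carbon and the metal to the α-carbon, as the iodine version shows. No stereocentre arises, and the hindered C3–C6 axis, undefined in the target, forms as a racemate. The step needs site selectivity in unit 1, which the iodine at C6 fixes, a single mode of closure in unit 2, which the two equivalent ortho methoxy groups of 9 secure, and arylation instead of protonation at C3, which the absence of any base or proton source secures, since a methyl ether cannot close on the ynone by itself and the C3–metal bond cannot be protonated. The two ortho methoxy groups of the arylpalladium disfavour syn carbopalladation of the alkyne and, together with the bulky SPhos, speed up the reductive elimination.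

Step 7
Reactants: 10 2-[4-(benzyloxy)phenyl]-3-[5,7-dimethoxy-2-(4-methoxyphenyl)-4-oxo-4H-chromen-6-yl]-5,7-dimethoxy-4H-chromen-4-one
Product: 11 stephaflavone B (5-hydroxy-3-[5-hydroxy-7-methoxy-2-(4-methoxyphenyl)-4-oxo-4H-chromen-6-yl]-2-(4-hydroxyphenyl)-7-methoxy-4H-chromen-4-one)
Conditions: BCl3 (excess), pentamethylbenzene, CH2Cl2, −78 °C to rt; then H2O
Reagents that add atoms: none
Why: Lewis acid cleavage of aryl ethers: BCl3 should remove the benzyl group at low temperature (pentamethylbenzene traps the benzyl cation) and on warming cleave only the two methyl ethers at C5, since only these can form a six-membered boron chelate with the peri C4 carbonyl group, a selectivity well known for polymethoxyflavones.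

Compound list
1 | acacetin (5,7-dihydroxy-2-(4-methoxyphenyl)-4H-chromen-4-one) | COc1ccc(-c2cc(=O)c3c(O)cc(O)cc3o2)cc1 | starting material
2 | 5-hydroxy-7-methoxy-2-(4-methoxyphenyl)-4H-chromen-4-one | COc1ccc(-c2cc(=O)c3c(O)cc(OC)cc3o2)cc1 | intermediate
3 | 5-hydroxy-6-iodo-7-methoxy-2-(4-methoxyphenyl)-4H-chromen-4-one | COc1ccc(-c2cc(=O)c3c(O)c(I)c(OC)cc3o2)cc1 | intermediate
4 | 6-iodo-5,7-dimethoxy-2-(4-methoxyphenyl)-4H-chromen-4-one | COc1ccc(-c2cc(=O)c3c(OC)c(I)c(OC)cc3o2)cc1 | intermediate
5 | 1-(benzyloxy)-4-ethynylbenzene | C#Cc1ccc(OCc2ccccc2)cc1 | starting material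
6 | 2,4,6-trimethoxybenzaldehyde | COc1cc(OC)c(C=O)c(OC)c1 | starting material
7 | lithium [4-(benzyloxy)phenyl]acetylide | [Li]C#Cc1ccc(OCc2ccccc2)cc1 | intermediate
8 | racemic 3-[4-(benzyloxy)phenyl]-1-(2,4,6-trimethoxyphenyl)prop-2-yn-1-ol | COc1cc(OC)c(C(O)C#Cc2ccc(OCc3ccccc3)cc2)c(OC)c1 | intermediate
9 | 3-[4-(benzyloxy)phenyl]-1-(2,4,6-trimethoxyphenyl)prop-2-yn-1-one | COc1cc(OC)c(C(=O)C#Cc2ccc(OCc3ccccc3)cc2)c(OC)c1 | intermediate
10 | 2-[4-(benzyloxy)phenyl]-3-[5,7-dimethoxy-2-(4-methoxyphenyl)-4-oxo-4H-chromen-6-yl]-5,7-dimethoxy-4H-chromen-4-one | COc1ccc(-c2cc(=O)c3c(OC)c(-c4c(-c5ccc(OCc6ccccc6)cc5)oc5cc(OC)cc(OC)c5c4=O)c(OC)cc3o2)cc1 | intermediate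
11 | stephaflavone B | COc1ccc(-c2cc(=O)c3c(O)c(-c4c(-c5ccc(O)cc5)oc5cc(OC)cc(O)c5c4=O)c(OC)cc3o2)cc1 | target

Total step count: 7. Longest linear sequence: 5 steps (1, 2, 3, 6, 7).

Steps most likely to fail

Risk 1 (step 6): The aryl methyl ether oxygen may be too weak a nucleophile for an alkyne held by a crowded arylpalladium. The oxidative-addition complex could then decay by homocoupling, acetate could add to the bound alkyne in place of the ether oxygen, or silver alone could close the ynone without aryl transfer. The fallback splits the event into known reactions. It sets out from 9 and 4 and comes back at 10. ICl in CH2Cl2 at −78 °C closes 9 to 2-[4-(benzyloxy)phenyl]-3-iodo-5,7-dimethoxy-4H-chromen-4-one F1. Miyaura borylation of 4 (B2pin2, PdCl2(dppf), KOAc, 1,4-dioxane, 90 °C) gives 5,7-dimethoxy-2-(4-methoxyphenyl)-6-(4,4,5,5-tetramethyl-1,3,2-dioxaborolan-2-yl)-4H-chromen-4-one F2. Suzuki–Miyaura coupling of the two (Pd(OAc)2, SPhos, K3PO4, toluene–water, 100 °C) gives 10.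

Risk 2 (step 7): Selectivity among the five methyl ethers may be lost. The 7-OMe of unit 1 lies next to the new axis and near the C4 carbonyl group of unit 2, so a wider boron chelate might trigger its cleavage. The crowded 5-OMe of unit 1 may also lag behind and call for harsher treatment. The fallback changes the masking plan so that the crowded oxygen carries a group that BCl3 removes well below the threshold for methyl ethers. It sets out from 3 and comes back at 11. Alkylation of 3 (2-bromopropane, K2CO3, DMF, 70 °C) gives 6-iodo-5-isopropoxy-7-methoxy-2-(4-methoxyphenyl)-4H-chromen-4-one F3. Coupling with 9 under the conditions of step 6 gives 2-[4-(benzyloxy)phenyl]-3-[5-isopropoxy-7-methoxy-2-(4-methoxyphenyl)-4-oxo-4H-chromen-6-yl]-5,7-dimethoxy-4H-chromen-4-one F4. BCl3 with pentamethylbenzene (CH2Cl2, −78 to 0 °C) then removes the isopropyl and benzyl groups in the cold. Only the ordinary, unhindered 5-OMe of unit 2 is left for chelation-controlled cleavage, which gives 11.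

Risk 3 (step 4): The carbinol flanked by a trimethoxyphenyl ring and an alkyne may ionise on work-up or on silica, followed by substitution or rearrangement. The fallback avoids the alcohol oxidation level altogether. It sets out from 5 and comes back at 9. Commercial 2,4,6-trimethoxybenzoic acid is converted with (COCl)2 and catalytic DMF in CH2Cl2 into 2,4,6-trimethoxybenzoyl chloride F5. An acyl Sonogashira coupling of this chloride with 5 (PdCl2(PPh3)2, CuI, Et3N, THF, rt) gives 9 directly.

Further compounds
F1 | step 6 | 2-[4-(benzyloxy)phenyl]-3-iodo-5,7-dimethoxy-4H-chromen-4-one | COc1cc(OC)c2c(=O)c(I)c(-c3ccc(OCc4ccccc4)cc3)oc2c1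
F2 | step 6 | 5,7-dimethoxy-2-(4-methoxyphenyl)-6-(4,4,5,5-tetramethyl-1,3,2-dioxaborolan-2-yl)-4H-chromen-4-one | COc1ccc(-c2cc(=O)c3c(OC)c(B4OC(C)(C)C(C)(C)O4)c(OC)cc3o2)cc1
F3 | step 7 | 6-iodo-5-isopropoxy-7-methoxy-2-(4-methoxyphenyl)-4H-chromen-4-one | COc1ccc(-c2cc(=O)c3c(OC(C)C)c(I)c(OC)cc3o2)cc1
F4 | step 7 | 2-[4-(benzyloxy)phenyl]-3-[5-isopropoxy-7-methoxy-2-(4-methoxyphenyl)-4-oxo-4H-chromen-6-yl]-5,7-dimethoxy-4H-chromen-4-one | COc1ccc(-c2cc(=O)c3c(OC(C)C)c(-c4c(-c5ccc(OCc6ccccc6)cc5)oc5cc(OC)cc(OC)c5c4=O)c(OC)cc3o2)cc1
F5 | step 4 | 2,4,6-trimethoxybenzoyl chloride | COc1cc(OC)c(C(=O)Cl)c(OC)c1
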